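The numbers in the tables come from a simulation for substances that don't exist; scatter was added.

Leave the feeds as written.

| flask | starting material | second substrate | capture agent | free catalyst | temperature | remark | time |
|---|---|---|---|---|---|---|---|
| dawn | 13 mM | 13 mM | 1.3 mM | 0.13 mM | −15 °C | run made earlier |  |
| autumn | 13 mM | 13 mM | 1.8 mM | 0.13 mM | 0 °C | run made earlier |  |
| spring | 13 mM | 13 mM | 2.9 mM | 0.13 mM | −15 °C | run made earlier |  |
| gamma | 13 mM (fed, over 1.5 min) | 13.0 mM | 1.30 mM | 0.13 mM | 0 °C | all else is in the flask from the start; the feed brings no volume worth counting | 40 min |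
| beta | 13 mM | 13.0 mM | 1.30 mM | 0.13 mM | 0 °C | everything together at the start | 40 min |
| eta | 13 mM | 13.0 mM (fed, over 15 min) | 1.30 mM | 0.13 mM |  | the addition at −40 °C, then warmed to 0 °C; the feed brings no volume worth counting | 40 min |
| theta | 13 mM | 13.0 mM (fed, over 15 min) | 1.30 mM | 0.13 mM | 0 °C | all else is in the flask from the start; the feed brings no volume worth counting | 40 min |
| epsilon | 13 mM (fed, over 15 min) | 13.0 mM | 1.30 mM | 0.13 mM | 0 °C | all else is in the flask from the start; the feed brings no volume worth counting | 40 min |

- dawn (time / min: target / %): 4.00: 3.0; 12.0: 3.7; 25.0: 5.3; 30.0: 6.9; 50.0: 8.3; 60.0: 7.9; 80.0: 9.4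
- autumn (time / min: target / %): 6.00: 6.6; 12.0: 6.0; 15.0: 8.5; 25.0: 11.4; 30.0: 10.3; 40.0: 12.6
- spring (time / min: target / %): 4.00: 2.1; 12.0: 2.8; 25.0: 3.3; 30.0: 2.9; 50.0: 4.9; 60.0: 5.1; 80.0: 5.4

(readings scatter by 1 percentage point)

- reactions considered so far: starting material + free catalyst <-> catalyst intermediate A; catalyst intermediate A -> free catalyst + target; second substrate + free catalyst <-> catalyst intermediate B; catalyst intermediate B -> free catalyst + second product; catalyst intermediate B + capture agent -> trapped intermediate

- the best flask by amount of target, in percent of the starting material charged; "all alike" if 1.5 percentage points covers them all (gamma / beta / eta / theta / epsilon / all alike)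
- amount of target at the end, in percent of the starting material charged, gamma
- amount of target at the end, in percent of the starting material charged, beta
- amount of target at the end, in percent of the starting material charged, eta
- amount of target at the end, in percent of the starting material charged, theta
- amount of target at the end, in percent of the starting material charged, epsilon

Free catalyst works two rounds in these flasks. Through catalyst intermediate A it turns starting material into target; through catalyst intermediate B it turns second substrate into second product. Catalyst intermediate B can also meet capture agent and leave as trapped intermediate, which does not return.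

I write the balance of the catalyst, the reagent charged in the smaller amount: charged catalyst equals its working forms plus trapped intermediate. Capture agent stands at 1.30 mM against 0.13 mM of catalyst, and trapping one catalyst per capture agent can use 10.0 % of that charge, so 90.0 % of it stays beside the catalyst even when the catalyst is all trapped.

I therefore carry the turnover number: target made per catalyst trapped. I treat autumn's catalyst as trapped by its last reading, which is an assumption. That reading gives 12.6 at 1.8 mM of capture agent. Scaled inversely to 1.30 mM, it becomes 17.4. The scaling is rough: from dawn to spring, the last target reading falls from 9.4 % to 5.4 %, less steeply than the inverse of capture agent.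

When you come at 40 min, I expect beta, its catalyst again counted as trapped, to hold 17.4 % target and 82.6 % starting material. Each target needs starting material, while each trapping needs second substrate and capture agent. Slow second substrate should therefore raise the turnover number in theta, and slow starting material should lower it in epsilon.

The forecast picks theta: gamma 15.3 %, beta 16 %, eta 13.5 %, theta 20.5 %, epsilon 10.5 %. For theta it says “catalyst is spared early”. My beta figure is higher than its figure.

The flasks give gamma 15.1 %, beta 15.9 %, eta 14.2 %, theta 24.4 % and epsilon 9.56 %; the best is theta.

    starting material + free catalyst ⇌ catalyst intermediate A (K = 540 L mol⁻¹, k = 2.60 L mol⁻¹ s⁻¹, Ea = 41.0 kJ mol⁻¹, ΔH = 2.00 kJ mol⁻¹)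
    catalyst intermediate A → free catalyst + target (k = 0.320 s⁻¹, Ea = 66.0 kJ mol⁻¹)
    second substrate + free catalyst ⇌ catalyst intermediate B (K = 190 L mol⁻¹, k = 4.50 L mol⁻¹ s⁻¹, Ea = 42.0 kJ mol⁻¹, ΔH = −78.0 kJ mol⁻¹)
    catalyst intermediate B → free catalyst + second product (k = 0.110 s⁻¹, Ea = 60.0 kJ mol⁻¹)
    catalyst intermediate B + capture agent → trapped intermediate (k = 3.90 L mol⁻¹ s⁻¹, Ea = 43.0 kJ mol⁻¹)
    (constants at 0 °C)

In theta at 40.0 min, catalyst intermediate B goes on to free catalyst 24 times for each time it is trapped, and 90.5 % of the catalyst charged stands as trapped intermediate. Theta's turnover number, reckoned on the catalyst trapped at that time, is 27.0, higher than beta's 17.0 and than my 17.4. The neighbour of theta charged with 0.33 mM of free catalyst makes 56.2 % target, with a turnover number of 26.9.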